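Readings and results are calculated from invented constants; noise was put on by code.

The vessel is closed, stirred and held at one temperature, and in it a small loading of initiator turns free monomer into monomer in chains, with transfer agent present.

the same everywhere: free monomer 0.50 M
- south-east: transfer agent 5 mM; initiator 0.13 mol%; run made earlier
- north-west: transfer agent 5 mM; initiator 0.3 mol%; run made earlier
- flask: transfer agent 5.00 mM; initiator 0.2 mol%; time 10 h

| run | time / h | free monomer / % | monomer in chains / % |
|---|---|---|---|
| south-east | 0.667 | 97.9 | 1.4 |
| south-east | 2.00 | 90.8 | 11.5 |
| south-east | 4.00 | 80.8 | 18.4 |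
| south-east | 6.00 | 72.5 | 26.0 |
| south-east | 8.00 | 64.2 | 35.1 |
| north-west | 0.667 | 93.5 | 7.3 |
| north-west | 1.33 | 84.3 | 16.4 |
| north-west | 2.50 | 72.8 | 27.4 |
| north-west | 4.00 | 61.4 | 41.7 |
| north-west | 8.00 | 36.5 | 62.5 |

(readings scatter by 1 percentage point)



1. amount of free monomer in percent of the free monomer charged, at 1.0 h, 4.0 h and 10 h

Does a run slow down? We read the slope of the logarithm of free monomer against time, the share lost per hour. In the north-west run it is 0.119 /h from 1.33 h to 4.00 h, then 0.130 /h up to 8.00 h, no smaller. So within the scatter no slowing can be read in that run, and we let one slope serve each run, which treats free monomer as pseudo-first-order.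

Does the slope follow the loading? From the second reading to the last it is 0.0578 /h in the south-east run and 0.125 /h in the north-west run. That is a factor of 2.16 for a factor of 2.31 in loading, so the two go nearly in step. Dividing slope by loading gives 44.4 /h and 41.8 /h, with mean 43.1 /h. We call this the turnover per initiator: the free monomer one charged initiator takes up per hour, reckoned on the full charge of free monomer.

What does the new flask do? Its loading of 0.2 mol% gives a slope of 0.0863 /h, so we reckon 91.7%, 70.8% and 42.2% at the asked times. But the south-east run read 97.9% at 0.667 h, above the 96.2% of its slope, so a short delay may leave our figures slightly low.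

The forecast, which has a lag where ours has none, gives 93.3%, 72% and 43%: “Interpolating on a log-log basis to 0.2 mol% gives k ≈ 0.087 /h and a lag of about 0.2 h.”

The flask gives 92.5%, 71.6% and 44.9%, so the forecast held within the tolerance.

    free monomer + living end → monomer in chains + living end, rate k1*[living end]*[free monomer] (k = 1.50 /M/min)
    initiator + monomer in chains → initiator + over-reaction product (k = 2.20 /M/min)
    living end + transfer agent → dead chain (kL = 0.0740 /M/min)
    free monomer + initiator → living end + monomer in chains (k = 0.230 /M/min)

In this flask the half-life of free monomer by growth is 8.4 h at 3.87 h, shorter than the 32 h of the living end against transfer agent at 10.0 h, and the turnover per initiator from 4.0 h to 10 h comes to 38.9 /h, against the 43.1 /h carried from the runs. The living end in this flask stands at 9.80 × 10⁻⁴ M after 1.00 h and still at 8.07 × 10⁻⁴ M after 10.0 h.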